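**Flat is not finished.** A flat plateau tempts you to read equilibrium, yet a reaction also goes flat when its limiting reagent is spent. Here that candidate is Q, charged lower than J.

| setting | Tuesday's | Sunday's | Friday's | alder | ash | cedar |
|---|---|---|---|---|---|---|
| Q | 0.031 M | 0.015 M | 0.062 M | 0.031 M | 0.031 M (fed, over 6.0 d) | 0.031 M |
| J | 0.0316 M | 0.0316 M | 0.0316 M | 0.0316 M | 0.0316 M | 0.0316 M (fed, over 6.0 d) |
| remark | run made earlier | run made earlier | run made earlier | everything together at the start | all else is in the flask from the start; the feed brings no volume worth counting | all else is in the flask from the start; the feed brings no volume worth counting |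
| time |  |  |  | 10 d | 10 d | 10 d |

- Tuesday's (time / d: E / %): 2.08: 46.0; 4.00: 44.7; 6.00: 45.2; 8.00: 45.3; 10.0: 45.1
- Sunday's (time / d: E / %): 0.833: 56.8; 1.67: 61.3; 3.00: 62.3; 5.00: 62.3; 10.0: 62.3
- Friday's (time / d: E / %): 2.08: 30.4; 4.00: 30.2; 6.00: 30.5; 8.00: 30.1; 10.0: 31.0

(standard deviation of a reading: 0.5 percentage points)



* the flask that comes out highest in amount of E, in percent of the Q charged, or "all alike" when all lie within 1.5 percentage points (alder / ash / cedar / all alike)
* E at the end, in percent of the Q charged, alder
* E at the end, in percent of the Q charged, ash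
* E at the end, in percent of the Q charged, cedar

**Reading the runs.** E at the end falls as Q rises: 62.3 % from 0.015 M, 45.1 % from 0.031 M, 31.0 % from 0.062 M. My reading, which differs from the forecast, is that some loss of Q grows with c(Q). Sunday's tail gives a pseudo-first-order clock: the gap to the plateau shrinks from 5.5 percentage points to 1 point in 0.837 d, a half-life of Q of 0.340 d, rough because of the scatter.

**Ash, slowly.** At first, each portion of Q meets J at full charge. In the middle, Q settles where removal matches feed. This hold level, the feed rate times the half-life over ln(2), is the steady-state c(Q): 0.002537 M, lower than Sunday's charge. J is being used meanwhile, which will stretch the half-life. After the feed, 4.00 d remain, about 11.8 half-lives, so the last Q goes.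

**My reckoning.** Alder should repeat Tuesday's run and ash should reach at least Sunday's 62.3 %. Cedar should fall below Friday's 31.0 %, because in the half-life read from Sunday's run its feed brings 0.001792 M of J against 0.031 M of Q, a proportion worse than Friday's.

**The forecast.** It gives 45.3 % for alder, 45.2 % for ash and 45.2 % for cedar, so all alike, holding that “this is a true equilibrium”.

**The result.** Alder gives 45.3 %, ash 62.6 % and cedar 13.4 %, so the highest is ash.

    2 Q → Z (k = 7.45 × 10⁻⁴ M⁻¹ s⁻¹)
    Q + J → E + D (k = 8.80 × 10⁻⁴ M⁻¹ s⁻¹)
    Q + D → X (k = 0.00101 M⁻¹ s⁻¹)

**Hold level.** Alder ends with Q at 0 % and J at 55.5 % of its charge. In alder the half-life of Q by the step with J alone, with J as charged, is 0.29 d, shorter than ash's feed of 6.0 d, and at 6.00 d ash holds 0.002247 M of Q against the hold level of 0.00254 M. Charging 0.012 M of Q in ash's recipe lowers the hold level to 9.82 × 10⁻⁴ M, a factor of 2.58. That neighbour ends with E at 80.6 % and Z at 3.83 %, against Z at 9.83 % in ash, a factor of 2.57.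

The earlier runs and the new flask are calculated with made-up constants; noise was put on by code.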